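**Plan**

- Numbering: ring C5 (isopropenyl), C6 (OH), C7 (bears carbinol C11 with acetoxymethyl carbons C12 and C13), C8, C9, C10 (methyl, vinyl). The enabling feature is the 1,3-diol made up of the C6 and C11 hydroxyls across C7, with acetates on C12 and C13: it is the hydrate of an aldehyde–alkene adduct whose C11 cation one of these acetates can capture.
- Retrosynthesis: cut C6–C7 and C11–O (Prins closure of the only ring), then C5–C10 (Ireland–Claisen), then the ester C–O bond, the C7=C11 alkene (Knoevenagel) and the 6,7-alkene of geranyl acetate (ozonolysis).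
- Forward: geranyl acetate is cut to the C7 aldehyde, extended with dimethyl malonate, reduced, masked as an acetonide, esterified with 3-methylbut-3-enoic acid and rearranged. Diol release, acetylation and acid-to-aldehyde reduction give the open-chain aldehyde, and the cyclohexane ring closes in the last step.
- Stereochemistry: C5 and C10 come from the chiral boron enolate Ireland–Claisen (E(O) enolate, E-alkene, chair). C6 and C7 are relayed from them through the all-equatorial chair of the ring closure.

Key step: step 10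

Assumption: the (R,R)-bromoborane L*BBr, (4R,5R)-2-bromo-1,3-bis{[3,5-bis(trifluoromethyl)phenyl]sulfonyl}-4,5-diphenyl-1,3,2-diazaborolidine, SMILES BrB1N(S(=O)(=O)c2cc(cc(c2)C(F)(F)F)C(F)(F)F)[C@H](c2ccccc2)[C@@H](c2ccccc2)N1S(=O)(=O)c1cc(cc(c1)C(F)(F)F)C(F)(F)F, is taken to deliver the (2S,3S) acid from the E(O) enolate; if the sense of induction is the reverse, its (S,S) enantiomer is used with nothing else changed.

**Route**

Step 1
Reactants: 1 geranyl acetate
Product: 3 (2E)-3-methyl-6-oxohex-2-en-1-yl acetate, via ozonide 2 (not isolated)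
Conditions: O3 (1 equiv, Sudan red 7B end point), CH2Cl2, −78 °C; then Me2S, −78 °C → rt
Reagents that add atoms: ozone, [O-][O+]=O
Why: Ozonolysis with reductive work-up should cleave only the electron-rich 6,7-alkene, because the 2,3-alkene is deactivated by the allylic acetate and keeps its E geometry.

Step 2
Reactants: 3 (2E)-3-methyl-6-oxohex-2-en-1-yl acetate; 4 dimethyl malonate
Product: 5 dimethyl 2-[(4E)-6-acetoxy-4-methylhex-4-en-1-ylidene]propanedioate
Conditions: piperidine (cat.), AcOH (cat.), toluene, Dean–Stark, reflux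
Reagents that add atoms: none
Why: Knoevenagel condensation of an aliphatic aldehyde with a malonate under piperidinium acetate catalysis with azeotropic removal of water installs C11 with both carboxyl carbons (C12, C13) in one operation.

Step 3
Reactants: 5 dimethyl 2-[(4E)-6-acetoxy-4-methylhex-4-en-1-ylidene]propanedioate
Product: 6 (2E)-7-(hydroxymethyl)-3-methylocta-2,6-diene-1,8-diol
Conditions: iBu2AlH (7 equiv), CH2Cl2, −78 → 0 °C; aq. potassium sodium tartrate
Reagents that add atoms: none
Why: Hydride reduction with iBu2AlH in a non-coordinating solvent should reduce the alkylidene malonate 1,2-wise to the 2-alkylidene-1,3-diol and cleave the acetate in the same operation.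

Step 4
Reactants: 6 (2E)-7-(hydroxymethyl)-3-methylocta-2,6-diene-1,8-diol
Product: 7 (2E)-5-(2,2-dimethyl-1,3-dioxan-5-ylidene)-3-methylpent-2-en-1-ol
Conditions: Me2C(OMe)2, PPTS (cat.), acetone, rt; aq. NaHCO3
Reagents that add atoms: 2,2-dimethoxypropane, COC(C)(C)OC
Why: Acid-catalysed transacetalization (isopropylidene acetal formation) distinguishes the three primary hydroxyls, since only the 1,3-diol can close a six-membered cyclic acetal and the isolated allylic hydroxyl is returned free after work-up.

Step 5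
Reactants: 7 (2E)-5-(2,2-dimethyl-1,3-dioxan-5-ylidene)-3-methylpent-2-en-1-ol; 8 3-methylbut-3-enoic acid
Product: 9 (2E)-5-(2,2-dimethyl-1,3-dioxan-5-ylidene)-3-methylpent-2-en-1-yl 3-methylbut-3-enoate
Conditions: DCC, DMAP (5 mol %), CH2Cl2, −20 → 0 °C
Reagents that add atoms: none
Why: Steglich esterification at low temperature with little DMAP should acylate the primary allylic alcohol without moving the β,γ double bond of the acid into conjugation.

Step 6
Reactants: 9 (2E)-5-(2,2-dimethyl-1,3-dioxan-5-ylidene)-3-methylpent-2-en-1-yl 3-methylbut-3-enoate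
Product: 12 (2S,3S)-6-(2,2-dimethyl-1,3-dioxan-5-ylidene)-3-ethenyl-3-methyl-2-(prop-1-en-2-yl)hexanoic acid, via boron ketene acetal 10 (not isolated), via acyloxyborane 11 (not isolated)
Conditions: L*BBr (1.2 equiv), Et3N (1.5 equiv), toluene–hexane 2:1, −78 °C; then 4 °C; H2O
Reagents that add atoms: none
Why: In this enantioselective Ireland–Claisen rearrangement, soft enolization in a non-polar medium should give the E(O) boron ketene acetal 10, whose chair with the E-alkene (chain equatorial, methyl and isopropenyl axial) joins C5 to C10 with isopropenyl cis to methyl, while the C2-symmetric sulfonamide ligand selects the enolate face and the acetonide is expected to survive the amine-buffered boron halide as it does in boron aldol enolizations.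

Step 7
Reactants: 12 (2S,3S)-6-(2,2-dimethyl-1,3-dioxan-5-ylidene)-3-ethenyl-3-methyl-2-(prop-1-en-2-yl)hexanoic acid
Product: 13 (2S,3S)-3-ethenyl-8-hydroxy-7-(hydroxymethyl)-3-methyl-2-(prop-1-en-2-yl)oct-6-enoic acid
Conditions: AcOH–H2O–THF 3:1:1, rt
Reagents that add atoms: none
Why: Mild acid-catalysed acetal hydrolysis frees the 1,3-diol without touching the alkenes or the C5 stereocentre.

Step 8
Reactants: 13 (2S,3S)-3-ethenyl-8-hydroxy-7-(hydroxymethyl)-3-methyl-2-(prop-1-en-2-yl)oct-6-enoic acid
Product: 15 (2S,3S)-8-acetoxy-7-(acetoxymethyl)-3-ethenyl-3-methyl-2-(prop-1-en-2-yl)oct-6-enoic acid, via mixed anhydride 14 (not isolated)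
Conditions: Ac2O, pyridine, CH2Cl2, 0 °C → rt; then H2O–THF, rt
Reagents that add atoms: acetic anhydride, CC(=O)OC(C)=O
Why: Acetylation of the two primary allylic alcohols with Ac2O and pyridine (no DMAP, to spare the C5 centre) also acylates the carboxyl group, and the mixed anhydride 14 is hydrolysed back to the acid on aqueous treatment.

Step 9
Reactants: 15 (2S,3S)-8-acetoxy-7-(acetoxymethyl)-3-ethenyl-3-methyl-2-(prop-1-en-2-yl)oct-6-enoic acid
Product: 17 (2S,3S)-8-acetoxy-7-(acetoxymethyl)-3-ethenyl-3-methyl-2-(prop-1-en-2-yl)oct-6-enal, via acid chloride 16 (not isolated)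
Conditions: 1-chloro-N,N,2-trimethylprop-1-en-1-amine, CH2Cl2, 0 °C → rt; evaporate; LiAlH(OtBu)3 (1.1 equiv), THF, −78 °C
Reagents that add atoms: none
Why: Neutral acyl chloride formation with the α-chloroenamine followed by partial hydride reduction with LiAlH(OtBu)3 at −78 °C should stop at the aldehyde, leave the acetates alone and avoid base that could epimerize C5 or conjugate the isopropenyl group.

Step 10
Reactants: 17 (2S,3S)-8-acetoxy-7-(acetoxymethyl)-3-ethenyl-3-methyl-2-(prop-1-en-2-yl)oct-6-enal
Product: 20 2-[(1R,2R,3S,4S)-4-ethenyl-2-hydroxy-4-methyl-3-(prop-1-en-2-yl)cyclohexyl]-2-hydroxypropane-1,3-diyl diacetate (the target CNP0273389.1), via dioxolanylium stannate 18 (not isolated), via tertiary acetate 19 (not isolated)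
Conditions: SnCl4 (1.2 equiv), CH2Cl2, −78 °C; sat. aq. NaHCO3, −78 °C → rt; then DBU (0.1 equiv), CH2Cl2, rt
Reagents that add atoms: water, O
Why: Proposed new method: SnCl4 binds the C6 aldehyde, C7 of the C7=C11 alkene attacks C6, and the charge building up on C11 is taken over by the carbonyl oxygen of a flanking acetate to give the 2-methyl-1,3-dioxolan-2-ylium ion 18, which water opens at its C2 to hydroxy acetates, the tertiary ester 19 among them being moved to the primary oxygen by catalytic DBU through the five-membered orthoacid; the reasoning is that five-membered acyloxy participation should be faster than proton loss or chloride capture and should make up for the electron withdrawal the two acetoxy groups exert on the alkene. The closest known reactions are the acid-promoted Prins cyclization of citronellal to isopulegol and to p-menthane-3,8-diol and the capture of cations by a neighbouring acetate as in the Woodward and Prévost reactions. The one cyclohexane ring closes by a 6-exo-trig attack on the carbonyl carbon, with the alkene likewise exocyclic to the new ring. C6 and C7 are set in a chair in which the C5 isopropenyl group, the C10 vinyl group, the tin-bound oxygen and the C7=C11 terminus are all equatorial, the axial C10 methyl group adding a syn-diaxial penalty to an axial oxygen, so the hydroxyl should end up trans to both neighbours (6R,7R). The step needs chemoselectivity among three alkenes, and the substrate secures it: only the C7=C11 alkene can close a six-membered ring through a tertiary cation, whereas the isopropenyl group could close only a four-membered ring and the vinyl group only a four-membered ring or, through a secondary cation, a five-membered one. C11 carries two identical arms in 20, so it does not matter which acetate captures the cation.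

**Compound list**

1 | geranyl acetate, (2E)-3,7-dimethylocta-2,6-dien-1-yl acetate | CC(C)=CCC/C(C)=C/COC(C)=O | starting material
2 | (2E)-5-(5,5-dimethyl-1,2,4-trioxolan-3-yl)-3-methylpent-2-en-1-yl acetate (ozonide, racemic at the ring carbon, not isolated) | CC(=O)OC/C=C(\C)CCC1OOC(C)(C)O1 | intermediate
3 | (2E)-3-methyl-6-oxohex-2-en-1-yl acetate | CC(=O)OC/C=C(\C)CCC=O | intermediate
4 | dimethyl malonate | COC(=O)CC(=O)OC | starting material
5 | dimethyl 2-[(4E)-6-acetoxy-4-methylhex-4-en-1-ylidene]propanedioate | CC(=O)OC/C=C(\C)CCC=C(C(=O)OC)C(=O)OC | intermediate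
6 | (2E)-7-(hydroxymethyl)-3-methylocta-2,6-diene-1,8-diol | OC/C=C(\C)CCC=C(CO)CO | intermediate
7 | (2E)-5-(2,2-dimethyl-1,3-dioxan-5-ylidene)-3-methylpent-2-en-1-ol | OC/C=C(\C)CCC=C1COC(C)(C)OC1 | intermediate
8 | 3-methylbut-3-enoic acid | C=C(C)CC(=O)O | starting material
9 | (2E)-5-(2,2-dimethyl-1,3-dioxan-5-ylidene)-3-methylpent-2-en-1-yl 3-methylbut-3-enoate | C=C(C)CC(=O)OC/C=C(\C)CCC=C1COC(C)(C)OC1 | intermediate
10 | E(O) boron ketene acetal of 9: the enolate oxygen carries the (4R,5R)-diazaborolidinyl boron and the isopropenyl group is trans to that oxygen (not isolated) | C=C(C)/C=C(/OB1N(S(=O)(=O)c2cc(cc(c2)C(F)(F)F)C(F)(F)F)[C@H](c2ccccc2)[C@@H](c2ccccc2)N1S(=O)(=O)c1cc(cc(c1)C(F)(F)F)C(F)(F)F)OC/C=C(\C)CCC=C1COC(C)(C)OC1 | intermediate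
11 | acyloxyborane: the (2S,3S) acid 12 bound through its carboxyl oxygen to the same diazaborolidinyl boron (not isolated) | O=C(OB1N(S(=O)(=O)c2cc(cc(c2)C(F)(F)F)C(F)(F)F)[C@H](c2ccccc2)[C@@H](c2ccccc2)N1S(=O)(=O)c1cc(cc(c1)C(F)(F)F)C(F)(F)F)[C@@H](C(C)=C)[C@](C)(C=C)CCC=C1COC(C)(C)OC1 | intermediate
12 | (2S,3S)-6-(2,2-dimethyl-1,3-dioxan-5-ylidene)-3-ethenyl-3-methyl-2-(prop-1-en-2-yl)hexanoic acid | OC(=O)[C@@H](C(C)=C)[C@](C)(C=C)CCC=C1COC(C)(C)OC1 | intermediate
13 | (2S,3S)-3-ethenyl-8-hydroxy-7-(hydroxymethyl)-3-methyl-2-(prop-1-en-2-yl)oct-6-enoic acid | OC(=O)[C@@H](C(C)=C)[C@](C)(C=C)CCC=C(CO)CO | intermediate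
14 | acetic (2S,3S)-8-acetoxy-7-(acetoxymethyl)-3-ethenyl-3-methyl-2-(prop-1-en-2-yl)oct-6-enoic anhydride (not isolated) | CC(=O)OC(=O)[C@@H](C(C)=C)[C@](C)(C=C)CCC=C(COC(C)=O)COC(C)=O | intermediate
15 | (2S,3S)-8-acetoxy-7-(acetoxymethyl)-3-ethenyl-3-methyl-2-(prop-1-en-2-yl)oct-6-enoic acid | OC(=O)[C@@H](C(C)=C)[C@](C)(C=C)CCC=C(COC(C)=O)COC(C)=O | intermediate
16 | (2S,3S)-8-acetoxy-7-(acetoxymethyl)-3-ethenyl-3-methyl-2-(prop-1-en-2-yl)oct-6-enoyl chloride (not isolated) | ClC(=O)[C@@H](C(C)=C)[C@](C)(C=C)CCC=C(COC(C)=O)COC(C)=O | intermediate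
17 | (2S,3S)-8-acetoxy-7-(acetoxymethyl)-3-ethenyl-3-methyl-2-(prop-1-en-2-yl)oct-6-enal | O=C[C@@H](C(C)=C)[C@](C)(C=C)CCC=C(COC(C)=O)COC(C)=O | intermediate
18 | cyclized cation: 2-methyl-1,3-dioxolan-2-ylium ion whose ring carbons 4 and 5 are C11 and C12, with the second acetoxymethyl group on C11, SnCl4 on the C6 oxygen, ring stereocentres as in 20, either configuration at C11 (not isolated) | C=C[C@]1(C)CC[C@@H](C2(COC(C)=O)CO[C+](C)O2)[C@H](O[Sn-](Cl)(Cl)(Cl)Cl)[C@H]1C(=C)C | intermediate
19 | 2-[(1R,2R,3S,4S)-4-ethenyl-2-hydroxy-4-methyl-3-(prop-1-en-2-yl)cyclohexyl]-3-hydroxypropane-1,2-diyl diacetate, the C11 tertiary acetate, either configuration at C11 (not isolated) | C=C[C@]1(C)CC[C@@H](C(CO)(COC(C)=O)OC(C)=O)[C@H](O)[C@H]1C(=C)C | intermediate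
20 | 2-[(1R,2R,3S,4S)-4-ethenyl-2-hydroxy-4-methyl-3-(prop-1-en-2-yl)cyclohexyl]-2-hydroxypropane-1,3-diyl diacetate, CNP0273389.1 | C=C[C@]1(C)CC[C@@H](C(O)(COC(C)=O)COC(C)=O)[C@H](O)[C@H]1C(=C)C | target

**Step count and risks**

Total step count: 10. Longest linear sequence: 10 steps (1 to 20).

Steps most likely to fail:

1. Step 10. The alkene, made electron-poor by two allylic acetoxy groups, may attack the tin-bound aldehyde too slowly, so that ionization of an allylic acetate, proton loss from C11 or chloride capture outruns the acetate capture. Fallback: the same two bonds (C6–C7 and C11–O) would be made by an intramolecular nitrile oxide cycloaddition, a standard route to β-hydroxy ketones. Setting out from aldehyde 17, NH2OH·HCl and NaOAc in EtOH give the aldoxime F1. Aqueous NaOCl in CH2Cl2 at 0 °C oxidizes it to the nitrile oxide F2, which should add across the C7=C11 alkene through a chair with equatorial isopropenyl to give the isoxazoline F3. Mo(CO)6 in wet MeCN cleaves the N–O bond, and the imine hydrolyses to the β-hydroxy ketone F4. SmI2 in THF–MeOH then reduces the C6 ketone under electron-transfer conditions expected to favour the more stable equatorial alcohol, which returns to the route at the target 20.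

2. Step 6. The Lewis acidic boron bromide may open the isopropylidene acetal during the long rearrangement period. Fallback: the diol is carried through the rearrangement as silyl ethers. Setting out from ester 9, AcOH–H2O–THF frees the diol ester F5, and TBSCl with imidazole in DMF gives the bis(tert-butyldimethylsilyl) ether F6. The same bromoborane and Et3N convert it into the boron ketene acetal F7, which rearranges to the acyloxyborane F8 and gives the bis(silyl ether) acid F9 on aqueous work-up. HF·pyridine in THF then removes both silyl groups and returns to the route at the dihydroxy acid 13.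

3. Step 9. The hindered acyl chloride may be reduced past the aldehyde, or may lose the C5 configuration through ketene formation. Fallback: the acid is taken down to the alcohol and re-oxidized. Setting out from acid 15, isobutyl chloroformate and N-methylmorpholine in THF at −15 °C give the mixed carbonic anhydride F10. NaBH4 in THF–H2O at 0 °C reduces it to the C6 primary alcohol F11 with the acetates intact. Dess–Martin oxidation buffered with NaHCO3 in CH2Cl2 returns to the route at aldehyde 17.

**Further compounds**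

F1 | step 10 | aldoxime of 17, (2S,3S)-8-acetoxy-7-(acetoxymethyl)-3-ethenyl-3-methyl-2-(prop-1-en-2-yl)oct-6-enal oxime | ON=C[C@@H](C(C)=C)[C@](C)(C=C)CCC=C(COC(C)=O)COC(C)=O
F2 | step 10 | nitrile oxide derived from F1 | [O-][N+]#C[C@@H](C(C)=C)[C@](C)(C=C)CCC=C(COC(C)=O)COC(C)=O
F3 | step 10 | isoxazoline: 3,3-bis(acetoxymethyl)-6-ethenyl-6-methyl-7-(prop-1-en-2-yl)-3,3a,4,5,6,7-hexahydro-2,1-benzoxazole with ring substituents placed as in 20 | C=C[C@]1(C)CC[C@@H]2C(=NOC2(COC(C)=O)COC(C)=O)[C@H]1C(=C)C
F4 | step 10 | β-hydroxy ketone: the C6 ketone corresponding to 20 | C=C[C@]1(C)CC[C@@H](C(O)(COC(C)=O)COC(C)=O)C(=O)[C@H]1C(=C)C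
F5 | step 6 | (2E)-8-hydroxy-7-(hydroxymethyl)-3-methylocta-2,6-dien-1-yl 3-methylbut-3-enoate | C=C(C)CC(=O)OC/C=C(\C)CCC=C(CO)CO
F6 | step 6 | bis(tert-butyldimethylsilyl) ether of F5 | C=C(C)CC(=O)OC/C=C(\C)CCC=C(CO[Si](C)(C)C(C)(C)C)CO[Si](C)(C)C(C)(C)C
F7 | step 6 | E(O) boron ketene acetal of F6 with the (4R,5R)-diazaborolidinyl boron | C=C(C)/C=C(/OB1N(S(=O)(=O)c2cc(cc(c2)C(F)(F)F)C(F)(F)F)[C@H](c2ccccc2)[C@@H](c2ccccc2)N1S(=O)(=O)c1cc(cc(c1)C(F)(F)F)C(F)(F)F)OC/C=C(\C)CCC=C(CO[Si](C)(C)C(C)(C)C)CO[Si](C)(C)C(C)(C)C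
F8 | step 6 | acyloxyborane of the bis(silyl ether) acid | O=C(OB1N(S(=O)(=O)c2cc(cc(c2)C(F)(F)F)C(F)(F)F)[C@H](c2ccccc2)[C@@H](c2ccccc2)N1S(=O)(=O)c1cc(cc(c1)C(F)(F)F)C(F)(F)F)[C@@H](C(C)=C)[C@](C)(C=C)CCC=C(CO[Si](C)(C)C(C)(C)C)CO[Si](C)(C)C(C)(C)C
F9 | step 6 | (2S,3S)-8-(tert-butyldimethylsilyloxy)-7-[(tert-butyldimethylsilyloxy)methyl]-3-ethenyl-3-methyl-2-(prop-1-en-2-yl)oct-6-enoic acid | OC(=O)[C@@H](C(C)=C)[C@](C)(C=C)CCC=C(CO[Si](C)(C)C(C)(C)C)CO[Si](C)(C)C(C)(C)C
F10 | step 9 | isobutyl carbonic mixed anhydride of acid 15 | CC(C)COC(=O)OC(=O)[C@@H](C(C)=C)[C@](C)(C=C)CCC=C(COC(C)=O)COC(C)=O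
F11 | step 9 | (2S,3S)-8-acetoxy-7-(acetoxymethyl)-3-ethenyl-3-methyl-2-(prop-1-en-2-yl)oct-6-en-1-ol | OC[C@@H](C(C)=C)[C@](C)(C=C)CCC=C(COC(C)=O)COC(C)=O
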